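**Plan**

- Retrosynthesis: both acetates go back to a bis-ester (CO2Me on C3 of the dihydrofuran, CH2CH2CO2Et on the arene). The C3a–C3 bond is then shifted back onto the ester carbon, which makes that carbon C4 (C=O) of a six-membered pyranone, i.e. a (2S)-flavanone. The C2–aryl bond is cut to a chromone plus an arylboronic acid, and the aryl–CH2 bond of the arm to a 6-bromochromone plus a zinc homoenolate.
- Enabling feature: in the ring O1–C2–C3–C3a–C7a, C3 carries the arene carbon C3a and an exocyclic one-carbon branch side by side. This C3a–C3(–C) array is the 1,2-aryl-shift isomer of the C4a–C4(=O)–C3 array of a chroman-4-one, so the five-membered ring can come from the six-membered one by oxidative migration of C4a.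
- Forward order: A ring (bought) → pyranone ring (chromone) → propanoate arm (Negishi) → B ring at C2 (asymmetric 1,4-addition) → contraction of the pyranone to the dihydrofuran → one reduction for both arms → acetates.
- Stereochemistry: C2 (S) from the Pd/(R)-t-BuPyOx catalyst. C3 follows from C2 in the ring contraction (anti iodination, migration with inversion gives 2,3-trans, which is also the thermodynamic epimer).

Key step: step 6

Remarks on the chemistry:
- The target is read as (2S,3R), which is the 2,3-trans isomer.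
- The sense of induction in step 5 is taken by analogy with cyclic enones, so the (R)-ligand is expected to give the (2S)-flavanone; if the opposite sense holds, the (S)-ligand is used.

**Route**

Step 1
Reactants: 1 1-(2-hydroxy-3-methoxyphenyl)ethan-1-one
Product: 2 1-(5-bromo-2-hydroxy-3-methoxyphenyl)ethan-1-one
Conditions: NBS (1.05 equiv), MeCN, 0 °C → rt
Reagents that add atoms: N-bromosuccinimide O=C1CCC(=O)N1Br
Why: Electrophilic aromatic bromination; both positions ortho to the OH are blocked (acetyl, OMe), so bromine should enter para to the OH, which is also meta to the acetyl group.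

Step 2
Reactants: 2 1-(5-bromo-2-hydroxy-3-methoxyphenyl)ethan-1-one
Product: 4 6-bromo-8-methoxy-4H-chromen-4-one, via enaminone 3 (not isolated)
Conditions: DMF dimethyl acetal (2 equiv), toluene, 100 °C; then conc. HCl, CH2Cl2, 40 °C
Reagents that add atoms: N,N-dimethylformamide dimethyl acetal COC(OC)N(C)C
Why: Enaminone chromone synthesis: condensation of the methyl ketone with the amide acetal, then acid-promoted addition of the phenol OH to the enaminone β-carbon and loss of dimethylamine closes the pyranone ring.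

Step 3
Reactants: 4 6-bromo-8-methoxy-4H-chromen-4-one; 5 (3-ethoxy-3-oxopropyl)zinc bromide (0.5 M in THF, 1.5 equiv)
Product: 6 ethyl 3-(8-methoxy-4-oxo-4H-chromen-6-yl)propanoate
Conditions: Pd(OAc)2 (2 mol %), SPhos (4 mol %), THF, rt → 45 °C
Reagents that add atoms: none
Why: Negishi cross-coupling of an aryl bromide with an ester-stabilised primary alkylzinc halide; the organozinc halide is too mild to add to the chromone enone, and the bulky biarylphosphine should favour reductive elimination over β-hydride loss.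

Step 4
Reactants: 7 (4-hydroxy-3-methoxyphenyl)boronic acid
Product: 8 [4-(2,2-dimethylpropanoyloxy)-3-methoxyphenyl]boronic acid
Conditions: PivCl (1.1 equiv), pyridine, CH2Cl2, 0 °C → rt; dilute aqueous HCl work-up
Reagents that add atoms: pivaloyl chloride CC(C)(C)C(Cl)=O
Why: Pyridine-mediated O-acylation of the phenol; any mixed B–O–acyl species should revert to B(OH)2 on aqueous work-up, and the pivalate makes the ring electron-poor for step 6.

Step 5
Reactants: 6 ethyl 3-(8-methoxy-4-oxo-4H-chromen-6-yl)propanoate; 8 [4-(2,2-dimethylpropanoyloxy)-3-methoxyphenyl]boronic acid (2 equiv)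
Product: 9 ethyl 3-[(2S)-2-[4-(2,2-dimethylpropanoyloxy)-3-methoxyphenyl]-8-methoxy-4-oxo-3,4-dihydro-2H-chromen-6-yl]propanoate
Conditions: Pd(OCOCF3)2 (5 mol %), (R)-t-BuPyOx (6 mol %), NH4PF6 (30 mol %), H2O (5 equiv), ClCH2CH2Cl, 60 °C
Reagents that add atoms: none
Why: Pd(II)-catalysed asymmetric conjugate addition of an arylboronic acid to a chromone; the aryl–Pd species inserts the C2=C3 bond from the face left open by the ligand tert-butyl group, which sets C2 as S, and water protonates the Pd enolate to release the flavanone.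

Step 6
Reactants: 9 ethyl 3-[(2S)-2-[4-(2,2-dimethylpropanoyloxy)-3-methoxyphenyl]-8-methoxy-4-oxo-3,4-dihydro-2H-chromen-6-yl]propanoate
Product: 12 methyl (2S,3S)-5-(3-ethoxy-3-oxopropyl)-7-methoxy-2-[4-(2,2-dimethylpropanoyloxy)-3-methoxyphenyl]-2,3-dihydro-1-benzofuran-3-carboxylate, via 4-methoxy-2H-chromene enol ether 10 (not isolated), via trans-3-iodanyl ketal 11 (not isolated)
Conditions: PhI(OAc)2 (1.3 equiv), conc. H2SO4 (1 equiv), HC(OMe)3, 0 °C → rt
Reagents that add atoms: trimethyl orthoformate COC(OC)OC (OMe groups of 10, 11 and the ester OMe of 12); (diacetoxyiodo)benzene CC(=O)OI(OC(C)=O)c1ccccc1 (PhI(OAc) unit of 11 only)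
Why: Acid and the orthoformate should turn the C4 ketone into its ketal and then the enol ether 10; iodine(III) attacks C3 anti to the C2 aryl group and methanol re-forms the C4 ketal to give 11, in which the ring bond C4–C4a lies antiperiplanar to the equatorial C3–I bond, so the arene carbon C4a shifts from C4 to C3 as PhI leaves, and the resulting dimethoxycarbenium ion at the old C4 is demethylated by acetate to the methyl ester. The closest known reaction type is the hypervalent-iodine (or thallium(III)) oxidative ring contraction of flavanones to trans-methyl 2-aryl-2,3-dihydrobenzofuran-3-carboxylates. The five-membered ring is not closed by cyclisation but by this 1,2-shift through a phenonium-type bridged transition state across C3–C4–C4a (6→5 contraction), with the O1–C2 and O1–C8a bonds untouched. C3 is set by substrate control from C2: anti iodination followed by migration with inversion gives the 2,3-trans ester (2S,3S), which is also the thermodynamic epimer at the enolisable C3, while C2 is not involved and keeps its configuration. The step needs migration of C4a and not of the C2 aryl group (isoflavone pathway) nor elimination to the flavone; the pivaloyloxy B ring has a low migratory aptitude and does not ionise the C2–O bond, and the diequatorial conformer of 11 aligns only the C4–C4a bond with the C–I bond. Any ethyl/methyl exchange at the side-chain ester is harmless because both esters are reduced in step 7.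

Step 7
Reactants: 12 methyl (2S,3S)-5-(3-ethoxy-3-oxopropyl)-7-methoxy-2-[4-(2,2-dimethylpropanoyloxy)-3-methoxyphenyl]-2,3-dihydro-1-benzofuran-3-carboxylate
Product: 13 4-[(2S,3R)-3-(hydroxymethyl)-5-(3-hydroxypropyl)-7-methoxy-2,3-dihydro-1-benzofuran-2-yl]-2-methoxyphenol
Conditions: LiAlH4 (4 equiv), THF, 0 °C → rt; aqueous NaOH work-up
Reagents that add atoms: none
Why: Hydride reduction of both esters to primary alcohols with concomitant cleavage of the aryl pivalate; ester reduction at 0 °C should outrun enolisation, and afterwards C3 is no longer epimerisable (the descriptor changes to 3R by priority only).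

Step 8
Reactants: 13 4-[(2S,3R)-3-(hydroxymethyl)-5-(3-hydroxypropyl)-7-methoxy-2,3-dihydro-1-benzofuran-2-yl]-2-methoxyphenol
Product: 14 [(2S,3R)-2-(4-acetoxy-3-methoxyphenyl)-5-(3-acetoxypropyl)-7-methoxy-2,3-dihydro-1-benzofuran-3-yl]methyl acetate
Conditions: Ac2O (5 equiv), pyridine, DMAP (cat.), CH2Cl2, rt
Reagents that add atoms: acetic anhydride CC(=O)OC(C)=O
Why: Nucleophile-catalysed acylation of all three hydroxyl groups; no stereocentre is involved.

Step 9
Reactants: 14 [(2S,3R)-2-(4-acetoxy-3-methoxyphenyl)-5-(3-acetoxypropyl)-7-methoxy-2,3-dihydro-1-benzofuran-3-yl]methyl acetate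
Product: 15 [(2S,3R)-5-(3-acetoxypropyl)-2-(4-hydroxy-3-methoxyphenyl)-7-methoxy-2,3-dihydro-1-benzofuran-3-yl]methyl acetate
Conditions: NH4OAc (10 equiv), MeOH/H2O 4:1, rt
Reagents that add atoms: none
Why: Chemoselective solvolysis of the aryl acetate under near-neutral conditions; the phenoxide is a far better leaving group than a primary alkoxide, so the two alkyl acetates should remain.

**Compound list**

1 | 1-(2-hydroxy-3-methoxyphenyl)ethan-1-one | CC(=O)c1cccc(OC)c1O | starting material
2 | 1-(5-bromo-2-hydroxy-3-methoxyphenyl)ethan-1-one | CC(=O)c1cc(Br)cc(OC)c1O | intermediate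
3 | (E)-1-(5-bromo-2-hydroxy-3-methoxyphenyl)-3-(dimethylamino)prop-2-en-1-one | CN(C)/C=C/C(=O)c1cc(Br)cc(OC)c1O | intermediate
4 | 6-bromo-8-methoxy-4H-chromen-4-one | COc1cc(Br)cc2c(=O)ccoc12 | intermediate
5 | (3-ethoxy-3-oxopropyl)zinc bromide | CCOC(=O)CC[Zn]Br | starting material
6 | ethyl 3-(8-methoxy-4-oxo-4H-chromen-6-yl)propanoate | CCOC(=O)CCc1cc(OC)c2occc(=O)c2c1 | intermediate
7 | (4-hydroxy-3-methoxyphenyl)boronic acid | COc1cc(B(O)O)ccc1O | starting material
8 | [4-(2,2-dimethylpropanoyloxy)-3-methoxyphenyl]boronic acid | COc1cc(B(O)O)ccc1OC(=O)C(C)(C)C | intermediate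
9 | ethyl 3-[(2S)-2-[4-(2,2-dimethylpropanoyloxy)-3-methoxyphenyl]-8-methoxy-4-oxo-3,4-dihydro-2H-chromen-6-yl]propanoate | CCOC(=O)CCc1cc(OC)c2c(c1)C(=O)C[C@@H](c1ccc(OC(=O)C(C)(C)C)c(OC)c1)O2 | intermediate
10 | ethyl 3-[(2S)-2-[4-(2,2-dimethylpropanoyloxy)-3-methoxyphenyl]-4,8-dimethoxy-2H-chromen-6-yl]propanoate | CCOC(=O)CCc1cc(OC)c2c(c1)C(OC)=C[C@@H](c1ccc(OC(=O)C(C)(C)C)c(OC)c1)O2 | intermediate
11 | ethyl 3-[(2R,3R)-3-[acetoxy(phenyl)-λ3-iodanyl]-2-[4-(2,2-dimethylpropanoyloxy)-3-methoxyphenyl]-4,4,8-trimethoxy-3,4-dihydro-2H-chromen-6-yl]propanoate (2,3-trans) | CCOC(=O)CCc1cc(OC)c2c(c1)C(OC)(OC)[C@H](I(OC(C)=O)c1ccccc1)[C@@H](c1ccc(OC(=O)C(C)(C)C)c(OC)c1)O2 | intermediate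
12 | methyl (2S,3S)-5-(3-ethoxy-3-oxopropyl)-7-methoxy-2-[4-(2,2-dimethylpropanoyloxy)-3-methoxyphenyl]-2,3-dihydro-1-benzofuran-3-carboxylate | COc1cc([C@H]2Oc3c(OC)cc(CCC(=O)OCC)cc3[C@@H]2C(=O)OC)ccc1OC(=O)C(C)(C)C | intermediate
13 | 4-[(2S,3R)-3-(hydroxymethyl)-5-(3-hydroxypropyl)-7-methoxy-2,3-dihydro-1-benzofuran-2-yl]-2-methoxyphenol | COc1cc([C@H]2Oc3c(OC)cc(CCCO)cc3[C@@H]2CO)ccc1O | intermediate
14 | [(2S,3R)-2-(4-acetoxy-3-methoxyphenyl)-5-(3-acetoxypropyl)-7-methoxy-2,3-dihydro-1-benzofuran-3-yl]methyl acetate | COc1cc([C@H]2Oc3c(OC)cc(CCCOC(C)=O)cc3[C@@H]2COC(C)=O)ccc1OC(C)=O | intermediate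
15 | [(2S,3R)-5-(3-acetoxypropyl)-2-(4-hydroxy-3-methoxyphenyl)-7-methoxy-2,3-dihydro-1-benzofuran-3-yl]methyl acetate | COc1cc([C@H]2Oc3c(OC)cc(CCCOC(C)=O)cc3[C@@H]2COC(C)=O)ccc1O | target

**Step count**

Total: 9 steps. Longest linear sequence: 8 steps (1, 2, 3, 5, 6, 7, 8, 9); step 4 is a one-step side branch.

**Steps most likely to fail**

Step 6. The wrong group may migrate (the C2 aryl group, leading to the isoflavone skeleton), the iodane may eliminate to the flavone, or the electron-rich A ring may be oxidised. The fallback replaces the ketone by an alkene as the substrate of the contraction and sets out from 9. Reduction with NaBH4 (MeOH/THF, 0 °C) should give the 2,4-cis alcohol ethyl 3-[(2S,4S)-4-hydroxy-8-methoxy-2-[4-(2,2-dimethylpropanoyloxy)-3-methoxyphenyl]-3,4-dihydro-2H-chromen-6-yl]propanoate F1. Dehydration with Burgess reagent (THF, 50 °C) should give the flav-3-ene ethyl 3-[(2S)-8-methoxy-2-[4-(2,2-dimethylpropanoyloxy)-3-methoxyphenyl]-2H-chromen-6-yl]propanoate F2. Oxythallation with Tl(NO3)3·3H2O in MeOH/HC(OMe)3 (0 °C) places the metal at C3 anti to the aryl group and a benzylic cation at C4, and the same C4a shift should give the trans acetal ethyl 3-[(2S,3S)-3-(dimethoxymethyl)-7-methoxy-2-[4-(2,2-dimethylpropanoyloxy)-3-methoxyphenyl]-2,3-dihydro-1-benzofuran-5-yl]propanoate F3. Hydrolysis (1 M HCl, acetone, rt) should give the aldehyde ethyl 3-[(2S,3S)-3-formyl-7-methoxy-2-[4-(2,2-dimethylpropanoyloxy)-3-methoxyphenyl]-2,3-dihydro-1-benzofuran-5-yl]propanoate F4. LiAlH4 (THF, 0 °C) then reduces aldehyde and ethyl ester and cleaves the pivalate, and the sequence comes back to the route at triol 13.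

Step 5. Facial discrimination on the 8-methoxychromone may be poor, protodeboronation may outrun transmetalation, or the ee may erode through reversible ring opening. The fallback gives up catalyst control of the C–C bond formation in favour of kinetic resolution and sets out from 6 and 8. The achiral catalyst Pd(OCOCF3)2/2,2'-bipyridine (NH4PF6, H2O, ClCH2CH2Cl, 60 °C) should give the racemic flavanone ethyl 3-[(2RS)-2-[4-(2,2-dimethylpropanoyloxy)-3-methoxyphenyl]-8-methoxy-4-oxo-3,4-dihydro-2H-chromen-6-yl]propanoate F5. Asymmetric transfer hydrogenation with RuCl(p-cymene)[(R,R)-TsDPEN] (HCO2H/Et3N, EtOAc, rt, stopped just past half conversion) should reduce the (2R) ketone to the cis alcohol ethyl 3-[(2R,4R)-4-hydroxy-8-methoxy-2-[4-(2,2-dimethylpropanoyloxy)-3-methoxyphenyl]-3,4-dihydro-2H-chromen-6-yl]propanoate F6. The unreduced (2S) ketone is separated by chromatography, and the sequence comes back to the route at 9.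

Step 3. The alkylzinc may be lost by β-hydride elimination or protodemetalation (giving the debrominated chromone), or the chromone enone may be attacked. The fallback installs the arm before the pyranone ring exists, by sp2 coupling, and sets out from 2. A Heck reaction with ethyl acrylate (Pd(OAc)2, P(o-tol)3, Et3N, DMF, 100 °C) should give ethyl (E)-3-(3-acetyl-4-hydroxy-5-methoxyphenyl)prop-2-enoate F7. Hydrogenation (H2, Pd/C, EtOAc, rt) should give ethyl 3-(3-acetyl-4-hydroxy-5-methoxyphenyl)propanoate F8. DMF dimethyl acetal (toluene, 100 °C) gives the enaminone ethyl 3-[3-[(E)-3-(dimethylamino)prop-2-enoyl]-4-hydroxy-5-methoxyphenyl]propanoate F9, which is cyclised without isolation (conc. HCl, CH2Cl2, 40 °C), and the sequence comes back to the route at 6.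

**Further compounds**

F1 | step 6 | ethyl 3-[(2S,4S)-4-hydroxy-8-methoxy-2-[4-(2,2-dimethylpropanoyloxy)-3-methoxyphenyl]-3,4-dihydro-2H-chromen-6-yl]propanoate | CCOC(=O)CCc1cc(OC)c2c(c1)[C@@H](O)C[C@@H](c1ccc(OC(=O)C(C)(C)C)c(OC)c1)O2
F2 | step 6 | ethyl 3-[(2S)-8-methoxy-2-[4-(2,2-dimethylpropanoyloxy)-3-methoxyphenyl]-2H-chromen-6-yl]propanoate | CCOC(=O)CCc1cc(OC)c2c(c1)C=C[C@@H](c1ccc(OC(=O)C(C)(C)C)c(OC)c1)O2
F3 | step 6 | ethyl 3-[(2S,3S)-3-(dimethoxymethyl)-7-methoxy-2-[4-(2,2-dimethylpropanoyloxy)-3-methoxyphenyl]-2,3-dihydro-1-benzofuran-5-yl]propanoate | COc1cc([C@H]2Oc3c(OC)cc(CCC(=O)OCC)cc3[C@@H]2C(OC)OC)ccc1OC(=O)C(C)(C)C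
F4 | step 6 | ethyl 3-[(2S,3S)-3-formyl-7-methoxy-2-[4-(2,2-dimethylpropanoyloxy)-3-methoxyphenyl]-2,3-dihydro-1-benzofuran-5-yl]propanoate | COc1cc([C@H]2Oc3c(OC)cc(CCC(=O)OCC)cc3[C@@H]2C=O)ccc1OC(=O)C(C)(C)C
F5 | step 5 | ethyl 3-[(2RS)-2-[4-(2,2-dimethylpropanoyloxy)-3-methoxyphenyl]-8-methoxy-4-oxo-3,4-dihydro-2H-chromen-6-yl]propanoate | CCOC(=O)CCc1cc(OC)c2c(c1)C(=O)CC(c1ccc(OC(=O)C(C)(C)C)c(OC)c1)O2
F6 | step 5 | ethyl 3-[(2R,4R)-4-hydroxy-8-methoxy-2-[4-(2,2-dimethylpropanoyloxy)-3-methoxyphenyl]-3,4-dihydro-2H-chromen-6-yl]propanoate | CCOC(=O)CCc1cc(OC)c2c(c1)[C@H](O)C[C@H](c1ccc(OC(=O)C(C)(C)C)c(OC)c1)O2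
F7 | step 3 | ethyl (E)-3-(3-acetyl-4-hydroxy-5-methoxyphenyl)prop-2-enoate | CCOC(=O)/C=C/c1cc(OC)c(O)c(C(C)=O)c1
F8 | step 3 | ethyl 3-(3-acetyl-4-hydroxy-5-methoxyphenyl)propanoate | CCOC(=O)CCc1cc(OC)c(O)c(C(C)=O)c1
F9 | step 3 | ethyl 3-[3-[(E)-3-(dimethylamino)prop-2-enoyl]-4-hydroxy-5-methoxyphenyl]propanoate | CCOC(=O)CCc1cc(OC)c(O)c(C(=O)/C=C/N(C)C)c1
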